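**Retrosynthetic overview**
- The enone is cut at the aryl–C(=O) bond: ortho-lithiation of the MOM-protected chroman, then acylation with a ready-made (E)-cinnamoyl Weinreb amide. The three MOM groups come off last.
- The prenyl group comes from a Wittig reaction on the lactol of a seven-membered aryl lactone, which also frees the C5 phenol.
- The pyran ring is closed by acid-catalysed addition of the neighbouring phenol to an isopropenyl group, before the prenyl alkene exists.
- Key step: the C3–C4 bond and the C3 stereocentre are made together. The nucleophilic β-carbon of a chiral carbene-bound homoenolate of (2E)-4-methylpenta-2,4-dienal adds to the electrophilic CH2 of an o-quinone methide from a symmetric 5-methoxyresorcinol unit.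
- Ring order: ring A is bought, then the seven-membered lactone (temporary), then the pyran ring, then the lactone is opened; ring B is bought.

Assumption: the target is the (3S)-chroman of the given SMILES; the (5aR,10bS) triazolium salt is taken to give the (4R)-lactone 9, and its commercially available mirror image is used instead, with nothing else changed, if the sense of induction proves opposite.

**Step 1**
Reactants: 1 2,4,6-trihydroxybenzaldehyde
Product: 2 2,6-dihydroxy-4-methoxybenzaldehyde
Conditions: Me2SO4 (1.0 equiv), K2CO3 (1.0 equiv), acetone, 0 °C → rt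
Reagents that add atoms: dimethyl sulfate, COS(=O)(=O)OC
Why: Williamson O-methylation, in which the 4-hydroxyl is the only one not hydrogen-bonded to the formyl group and is the most acidic, so one equivalent of Me2SO4 alkylates it selectively and leaves a symmetric resorcinol whose two hydroxyls and two ring CH positions are equivalent.

**Step 2**
Reactants: 2 2,6-dihydroxy-4-methoxybenzaldehyde
Product: 4 2-[(dimethylamino)methyl]-5-methoxybenzene-1,3-diol, via iminium phenoxide 3 (not isolated)
Conditions: Me2NH (2 M in THF, 3 equiv), NaBH(OAc)3 (1.5 equiv), THF, 0 °C → rt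
Reagents that add atoms: dimethylamine, CNC
Why: Reductive amination, in which dimethylamine condenses with the salicylaldehyde to an iminium phenoxide that NaBH(OAc)3 reduces to the benzylic amine (a Mannich base), the excess amine recapturing any quinone methide so that over-reduction to the methyl compound is held back.

**Step 3**
Reactants: 5 methacrolein
Product: 6 (2E)-4-methylpenta-2,4-dienal
Conditions: Ph3P=CHCHO (1.0 equiv), 5 (2.0 equiv), toluene, 60 °C; pentane trituration, distillation
Reagents that add atoms: (triphenylphosphoranylidene)acetaldehyde, O=CC=P(c1ccccc1)(c1ccccc1)c1ccccc1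
Why: Wittig olefination with a stabilised formyl ylide gives the E-enal, and the excess of the volatile, more electrophilic methacrolein keeps the dienal from reacting a second time.

**Step 4 (key step)**
Reactants: 4 2-[(dimethylamino)methyl]-5-methoxybenzene-1,3-diol; 6 (2E)-4-methylpenta-2,4-dienal
Product: 9 (4R)-6-hydroxy-8-methoxy-4-(prop-1-en-2-yl)-4,5-dihydro-1-benzoxepin-2(3H)-one, via ammonium iodide 7 (not isolated), via o-quinone methide 8 (not isolated)
Conditions: MeI (1.0 equiv), THF, rt, 12 h; then 6 (1.5 equiv), (5aR,10bS)-2-(2,4,6-trimethylphenyl)-5a,10b-dihydro-4H,6H-indeno[2,1-b][1,2,4]triazolo[4,3-d][1,4]oxazin-2-ium chloride (15 mol %), K2CO3 (2.2 equiv, ground), 4 Å molecular sieves, THF, −20 °C → rt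
Reagents that add atoms: none
Why: Proposed new method: N-methylation makes a trimethylammonium leaving group, sparingly soluble K2CO3 slowly releases the o-quinone methide by E1cB loss of NMe3, and the chiral triazolylidene turns the dienal into a Breslow-type homoenolate whose β-carbon (normally the electrophilic carbon of an enal) adds to the electrophilic exocyclic CH2 while the indane-fused catalyst shields one face so that C4 is formed R, after which the phenoxide closes the seven-membered lactone on the acyl azolium and frees the catalyst; the closest known reaction type is the NHC-catalysed enantioselective formal [4+3] annulation of enals with in situ generated o-quinone methides to 4,5-dihydro-1-benzoxepin-2(3H)-ones, here extended to a 2,4-dienal (β-attack as with cinnamaldehydes) and to an unprotected resorcinol-type quinone methide.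

**Step 5**
Reactants: 9 (4R)-6-hydroxy-8-methoxy-4-(prop-1-en-2-yl)-4,5-dihydro-1-benzoxepin-2(3H)-one
Product: 10 tricyclic chroman lactone (3R; 7-methoxy-2,2-dimethylchroman whose C5 oxygen is tied to C3 by an O–C(=O)–CH2 bridge)
Conditions: p-toluenesulfonic acid (anhydrous, 10 mol %), toluene (0.02 M), 60 °C
Reagents that add atoms: none
Why: Brønsted acid-catalysed intramolecular Markovnikov hydroalkoxylation, in which protonation of the 1,1-disubstituted alkene gives a tertiary cation that the adjacent free phenol traps in a six-membered ring, while the aryl lactone is inert to anhydrous acid and the stereocentre, which only neighbours the cation, is carried through unchanged.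

**Step 6**
Reactants: 10 tricyclic chroman lactone
Product: 12 (3S)-7-methoxy-2,2-dimethyl-3-(3-methylbut-2-en-1-yl)-3,4-dihydro-2H-chromen-5-ol, via lactol 11 (not isolated)
Conditions: iBu2AlH (1.05 equiv), toluene, −78 °C, 1 h; then cannulate into Ph3P=CMe2 [from iPrPPh3I (3.5 equiv), nBuLi (3.4 equiv), THF, 0 °C], −78 °C → rt
Reagents that add atoms: isopropyltriphenylphosphonium iodide, CC(C)[P+](c1ccccc1)(c1ccccc1)c1ccccc1.[I-]
Why: Partial reduction of the aryl lactone with iBu2AlH stops at the lactol aluminate at −78 °C, and its open hydroxy-aldehyde form undergoes Wittig olefination with the unstabilised isopropylidene ylide to the prenyl group (no E/Z issue), which frees the C5 phenol and does not touch the stereocentre β to the aldehyde.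

**Step 7**
Reactants: 12 (3S)-7-methoxy-2,2-dimethyl-3-(3-methylbut-2-en-1-yl)-3,4-dihydro-2H-chromen-5-ol
Product: 13 (3S)-7-methoxy-5-(methoxymethoxy)-2,2-dimethyl-3-(3-methylbut-2-en-1-yl)-3,4-dihydro-2H-chromene
Conditions: NaH (1.3 equiv), CH3OCH2Cl (1.5 equiv), THF/DMF, 0 °C → rt
Reagents that add atoms: chloromethyl methyl ether, COCCl
Why: O-alkylation of the unhindered, non-chelated sodium phenoxide (MOM protection) gives an ether that serves both as protecting group and as metalation director.

**Step 8**
Reactants: 14 2,4-dihydroxybenzaldehyde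
Product: 15 2,4-bis(methoxymethoxy)benzaldehyde
Conditions: CH3OCH2Cl (2.6 equiv), K2CO3 (4 equiv), acetone, reflux
Reagents that add atoms: chloromethyl methyl ether, COCCl
Why: Double MOM protection by O-alkylation of both phenoxides, the chelated 2-hydroxyl needing the excess reagent and heat.

**Step 9**
Reactants: 15 2,4-bis(methoxymethoxy)benzaldehyde
Product: 16 (2E)-3-[2,4-bis(methoxymethoxy)phenyl]-N-methoxy-N-methylprop-2-enamide
Conditions: (EtO)2P(O)CH2C(O)N(OMe)Me (1.2 equiv), NaH (1.2 equiv), THF, 0 °C → rt
Reagents that add atoms: diethyl [2-(methoxy(methyl)amino)-2-oxoethyl]phosphonate, CCOP(=O)(OCC)CC(=O)N(C)OC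
Why: Horner–Wadsworth–Emmons olefination with the stabilised phosphonate anion gives the E-configured α,β-unsaturated Weinreb amide.

**Step 10**
Reactants: 13 (3S)-7-methoxy-5-(methoxymethoxy)-2,2-dimethyl-3-(3-methylbut-2-en-1-yl)-3,4-dihydro-2H-chromene; 16 (2E)-3-[2,4-bis(methoxymethoxy)phenyl]-N-methoxy-N-methylprop-2-enamide
Product: 18 (2E)-3-[2,4-bis(methoxymethoxy)phenyl]-1-[(3S)-7-methoxy-5-(methoxymethoxy)-2,2-dimethyl-3-(3-methylbut-2-en-1-yl)-3,4-dihydro-2H-chromen-6-yl]prop-2-en-1-one, via aryllithium 17 (not isolated)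
Conditions: nBuLi (1.2 equiv), TMEDA (1.2 equiv), THF, 0 °C, 1 h; then 16 (1.2 equiv), −78 → 0 °C; H2O
Reagents that add atoms: none
Why: Directed ortho-metalation followed by Weinreb ketone synthesis, in which C6 lies between the chelating OMOM group and the OMe group and is lithiated in preference to C8 (flanked by OMe and the hindered ring oxygen), and the aryllithium adds 1,2 to the N-methoxy-N-methylamide to a chelated tetrahedral adduct that collapses to the E-enone only on work-up.

**Step 11**
Reactants: 18 the tris-MOM chalcone of step 10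
Product: 19 (2E)-3-(2,4-dihydroxyphenyl)-1-[(3S)-5-hydroxy-7-methoxy-2,2-dimethyl-3-(3-methylbut-2-en-1-yl)-3,4-dihydro-2H-chromen-6-yl]prop-2-en-1-one
Conditions: HCl (1.25 M in MeOH), rt, dark, argon
Reagents that add atoms: none
Why: Acid-catalysed acetal methanolysis removes all three MOM groups (the one ortho to the carbonyl fastest) under conditions mild enough to leave the E-enone, the prenyl alkene that is remote from any phenol, and the stereocentre untouched.

**Compound list**
1 | 2,4,6-trihydroxybenzaldehyde | O=Cc1c(O)cc(O)cc1O | starting material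
2 | 2,6-dihydroxy-4-methoxybenzaldehyde | COc1cc(O)c(C=O)c(O)c1 | intermediate
3 | 2-[(dimethyliminio)methyl]-3-hydroxy-5-methoxyphenolate (iminium phenoxide) | C[N+](C)=Cc1c(O)cc(OC)cc1[O-] | intermediate
4 | 2-[(dimethylamino)methyl]-5-methoxybenzene-1,3-diol | CN(C)Cc1c(O)cc(OC)cc1O | intermediate
5 | methacrolein (2-methylprop-2-enal) | CC(=C)C=O | starting material
6 | (2E)-4-methylpenta-2,4-dienal | CC(=C)/C=C/C=O | intermediate
7 | (2,6-dihydroxy-4-methoxyphenyl)-N,N,N-trimethylmethanaminium iodide | C[N+](C)(C)Cc1c(O)cc(OC)cc1O.[I-] | intermediate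
8 | 3-hydroxy-5-methoxy-2-methylidenecyclohexa-3,5-dien-1-one (o-quinone methide) | COC1=CC(=O)C(=C)C(O)=C1 | intermediate
9 | (4R)-6-hydroxy-8-methoxy-4-(prop-1-en-2-yl)-4,5-dihydro-1-benzoxepin-2(3H)-one | COc1cc(O)c2C[C@H](CC(=O)Oc2c1)C(C)=C | intermediate
10 | tricyclic chroman lactone: 7-methoxy-2,2-dimethylchroman whose C5 oxygen is tied to C3 by an O–C(=O)–CH2 bridge, R at C3 (chroman numbering) | COc1cc2OC(C)(C)[C@H]3CC(=O)Oc(c1)c2C3 | intermediate
11 | lactol of 10 (lactone C=O reduced to CH–OH, both anomers), R at C3 | COc1cc2OC(C)(C)[C@H]3CC(O)Oc(c1)c2C3 | intermediate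
12 | (3S)-7-methoxy-2,2-dimethyl-3-(3-methylbut-2-en-1-yl)-3,4-dihydro-2H-chromen-5-ol | COc1cc(O)c2C[C@H](CC=C(C)C)C(C)(C)Oc2c1 | intermediate
13 | (3S)-7-methoxy-5-(methoxymethoxy)-2,2-dimethyl-3-(3-methylbut-2-en-1-yl)-3,4-dihydro-2H-chromene | COc1cc(OCOC)c2C[C@H](CC=C(C)C)C(C)(C)Oc2c1 | intermediate
14 | 2,4-dihydroxybenzaldehyde | O=Cc1ccc(O)cc1O | starting material
15 | 2,4-bis(methoxymethoxy)benzaldehyde | COCOc1ccc(C=O)c(OCOC)c1 | intermediate
16 | (2E)-3-[2,4-bis(methoxymethoxy)phenyl]-N-methoxy-N-methylprop-2-enamide | CON(C)C(=O)/C=C/c1ccc(OCOC)cc1OCOC | intermediate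
17 | [(3S)-7-methoxy-5-(methoxymethoxy)-2,2-dimethyl-3-(3-methylbut-2-en-1-yl)-3,4-dihydro-2H-chromen-6-yl]lithium | [Li]c1c(OC)cc2c(c1OCOC)C[C@H](CC=C(C)C)C(C)(C)O2 | intermediate
18 | (2E)-3-[2,4-bis(methoxymethoxy)phenyl]-1-[(3S)-7-methoxy-5-(methoxymethoxy)-2,2-dimethyl-3-(3-methylbut-2-en-1-yl)-3,4-dihydro-2H-chromen-6-yl]prop-2-en-1-one | COc1cc2c(c(OCOC)c1C(=O)/C=C/c1ccc(OCOC)cc1OCOC)C[C@H](CC=C(C)C)C(C)(C)O2 | intermediate
19 | (2E)-3-(2,4-dihydroxyphenyl)-1-[(3S)-5-hydroxy-7-methoxy-2,2-dimethyl-3-(3-methylbut-2-en-1-yl)-3,4-dihydro-2H-chromen-6-yl]prop-2-en-1-one | COc1cc2c(c(O)c1C(=O)/C=C/c1ccc(O)cc1O)C[C@H](CC=C(C)C)C(C)(C)O2 | target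

**Step count**
Total: 11 steps. Longest linear sequence: 8 steps (1, 2, 4, 5, 6, 7, 10, 11) from 2,4,6-trihydroxybenzaldehyde.

**The three steps most likely to fail**

Step 4. The free, very electron-rich phenoxides of 7 and 9 can attack the quinone methide 8 and give methylene-bridged oligomers. The homoenolate can also be protonated at the β-carbon, which leads to the six-membered dihydrocoumarin instead. The ee with a dienal is untested. The fallback sets out from 2 and comes back at 9, and it replaces the ammonium precursor by a fully O-silylated, fluoride-triggered one so that no free phenol is present.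
- Silylation of 2 (tert-butyldimethylsilyl chloride, imidazole, DMF) gives 2,6-bis(tert-butyldimethylsilyloxy)-4-methoxybenzaldehyde F1.
- NaBH4 in MeOH gives [2,6-bis(tert-butyldimethylsilyloxy)-4-methoxyphenyl]methanol F2.
- Ac2O, pyridine and 4-(dimethylamino)pyridine give [2,6-bis(tert-butyldimethylsilyloxy)-4-methoxyphenyl]methyl acetate F3.
- CsF and 18-crown-6 in THF, with 6 and the same triazolium salt, cleave one silyl ether; the phenoxide expels acetate to give 3-(tert-butyldimethylsilyloxy)-5-methoxy-2-methylidenecyclohexa-3,5-dien-1-one F4.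
- The annulation then gives (4R)-6-(tert-butyldimethylsilyloxy)-8-methoxy-4-(prop-1-en-2-yl)-4,5-dihydro-1-benzoxepin-2(3H)-one F5, and HF·pyridine in THF returns 9.

Step 5. The tertiary cation sits next to the stereocentre, so reversible loss of the C3 proton (to the tetrasubstituted alkene) or a hydride shift would erode the ee. The fallback sets out from 9 and comes back at 10 and avoids a free cation. N-(phenylseleno)phthalimide with catalytic camphorsulfonic acid in CH2Cl2 at −20 °C closes the pyran ring through a seleniranium ion to the selenide of 10 in which one C2 methyl is a (phenylselanyl)methyl group F6 (both C2 epimers). Bu3SnH with azobis(isobutyronitrile) in toluene at 80 °C then reduces the C–Se bond to give 10.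

Step 10. The hindered, doubly ortho-substituted aryllithium may add in conjugate fashion to the enoyl amide or react sluggishly with it. The fallback sets out from 13 (with 15) and comes back at 18, and it builds the enone by condensation instead. The same aryllithium 17 is quenched with N-methoxy-N-methylacetamide to give 1-[(3S)-7-methoxy-5-(methoxymethoxy)-2,2-dimethyl-3-(3-methylbut-2-en-1-yl)-3,4-dihydro-2H-chromen-6-yl]ethanone F7. Claisen–Schmidt condensation of this ketone with 15 (KOH, EtOH, rt) gives 18.

**Further compounds**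
F1 | step 4 | 2,6-bis(tert-butyldimethylsilyloxy)-4-methoxybenzaldehyde | COc1cc(O[Si](C)(C)C(C)(C)C)c(C=O)c(O[Si](C)(C)C(C)(C)C)c1
F2 | step 4 | [2,6-bis(tert-butyldimethylsilyloxy)-4-methoxyphenyl]methanol | COc1cc(O[Si](C)(C)C(C)(C)C)c(CO)c(O[Si](C)(C)C(C)(C)C)c1
F3 | step 4 | [2,6-bis(tert-butyldimethylsilyloxy)-4-methoxyphenyl]methyl acetate | COc1cc(O[Si](C)(C)C(C)(C)C)c(COC(C)=O)c(O[Si](C)(C)C(C)(C)C)c1
F4 | step 4 | 3-(tert-butyldimethylsilyloxy)-5-methoxy-2-methylidenecyclohexa-3,5-dien-1-one | COC1=CC(=O)C(=C)C(O[Si](C)(C)C(C)(C)C)=C1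
F5 | step 4 | (4R)-6-(tert-butyldimethylsilyloxy)-8-methoxy-4-(prop-1-en-2-yl)-4,5-dihydro-1-benzoxepin-2(3H)-one | COc1cc(O[Si](C)(C)C(C)(C)C)c2C[C@H](CC(=O)Oc2c1)C(C)=C
F6 | step 5 | selenide of 10 in which one C2 methyl is a (phenylselanyl)methyl group, R at C3, both C2 epimers | COc1cc2OC(C)(C[Se]c4ccccc4)[C@H]3CC(=O)Oc(c1)c2C3
F7 | step 10 | 1-[(3S)-7-methoxy-5-(methoxymethoxy)-2,2-dimethyl-3-(3-methylbut-2-en-1-yl)-3,4-dihydro-2H-chromen-6-yl]ethanone | COc1cc2c(c(OCOC)c1C(C)=O)C[C@H](CC=C(C)C)C(C)(C)O2
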